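**Retrosynthetic overview**
- The target comes from its tris-silyl ether by one fluoride deprotection.
- Rings C and A are both made in one operation from an acyclic (S)-δ-hydroxy-3,5,7-triketo tert-butyl ester. Ring C closes first by cyclodehydration. Ring A then forms by loss of tert-butanol to an acylketene, 6π-electrocyclization and aromatization. Ring B is bought.
- The acyclic precursor is joined at C4–C3 (flavanone numbering) from the trianion of a side-chain-bearing 3,5-diketo ester and an (S)-β-hydroxy Weinreb amide.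
- The diketo ester comes from tert-butyl acetoacetate by Tsuji–Trost allylation and dianion acetylation. The allylic acetate comes from geranyl acetate by Shi epoxidation and epoxide-to-allylic-silyl-ether isomerization, which sets 6R.
- The Weinreb amide comes from ethyl 3,4-dihydroxybenzoate by silylation, Claisen condensation and asymmetric transfer hydrogenation, which sets the future C2.

Assumption: descriptors read from the SMILES are 2S (flavanone C2), 6R (side-chain carbinol) and 2E (side-chain alkene); each chiral catalyst is named as the antipode expected to give these centres.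

**Route**

Step 1
Reactants: 1 geranyl acetate, (2E)-3,7-dimethylocta-2,6-dien-1-yl acetate
Product: 2 (2E)-5-[(2R)-3,3-dimethyloxiran-2-yl]-3-methylpent-2-en-1-yl acetate
Conditions: D-fructose-derived Shi ketone (30 mol%), KHSO5, K2CO3, Bu4NHSO4, MeCN/CH2(OMe)2/aq. Na2B4O7 buffer (pH 10.5), 0 °C
Reagents that add atoms: potassium peroxymonosulfate, KHSO5, [K+].[O-]S(=O)(=O)OO
Why: Shi asymmetric epoxidation; the chiral dioxirane attacks the electron-rich distal alkene (the 2,3-alkene is deactivated by the allylic acetate) through a spiro transition state and sets C6 as R.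

Step 2
Reactants: 2 (2E)-5-[(2R)-3,3-dimethyloxiran-2-yl]-3-methylpent-2-en-1-yl acetate
Product: 3 (2E,6R)-6-[(tert-butyldimethylsilyl)oxy]-3,7-dimethylocta-2,7-dien-1-yl acetate
Conditions: TBSOTf, DBU, PhMe, −40 → 23 °C
Reagents that add atoms: tert-butyldimethylsilyl trifluoromethanesulfonate (TBSOTf), CC(C)(C)[Si](C)(C)OS(=O)(=O)C(F)(F)F
Why: Silyl-triflate/amidine epoxide-to-allylic-silyl-ether isomerization (Noyori type); the silylated epoxide opens at the tertiary carbon and loses a methyl proton, and because the C6–O bond is never broken the R configuration is retained.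

Step 3
Reactants: 4 tert-butyl acetoacetate (tert-butyl 3-oxobutanoate); 3 (2E,6R)-6-[(tert-butyldimethylsilyl)oxy]-3,7-dimethylocta-2,7-dien-1-yl acetate
Product: 5 tert-butyl (4E,8R)-2-acetyl-8-[(tert-butyldimethylsilyl)oxy]-5,9-dimethyldeca-4,9-dienoate (both C2 epimers)
Conditions: 4 (2 equiv), NaH (1.9 equiv), Pd(PPh3)4 (3 mol%), THF, 0 → 45 °C
Reagents that add atoms: none
Why: Tsuji–Trost allylic alkylation; zerovalent palladium ionizes the primary allylic acetate and the soft enolate attacks the unhindered terminus of the π-allyl complex to give the linear E product, leaving the remote silyl ether centre untouched.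

Step 4
Reactants: 5 tert-butyl (4E,8R)-2-acetyl-8-[(tert-butyldimethylsilyl)oxy]-5,9-dimethyldeca-4,9-dienoate; 6 N-methoxy-N-methylacetamide
Product: 7 tert-butyl (4E,8R)-8-[(tert-butyldimethylsilyl)oxy]-5,9-dimethyl-2-(3-oxobutanoyl)deca-4,9-dienoate (enol tautomers, both C2 epimers)
Conditions: LiN(iPr)2 (2.2 equiv), THF, −78 → 0 °C; then 6, −78 → 0 °C; 1 M HCl
Reagents that add atoms: none
Why: Weiler dianion acylation; the γ-carbanion of the β-keto ester dianion adds to the Weinreb amide, whose chelated tetrahedral intermediate prevents over-addition, giving the 3,5-diketo ester.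

Step 5
Reactants: 8 ethyl 3,4-dihydroxybenzoate
Product: 9 ethyl 3,4-bis[(tert-butyldimethylsilyl)oxy]benzoate
Conditions: TBSCl (2.4 equiv), imidazole, DMF, 23 °C
Reagents that add atoms: tert-butyldimethylsilyl chloride (TBSCl), CC(C)(C)[Si](C)(C)Cl
Why: Standard phenol silylation; the aryl silyl ethers survive the amide bases used later and leave with fluoride at the end.

Step 6
Reactants: 9 ethyl 3,4-bis[(tert-butyldimethylsilyl)oxy]benzoate; 6 N-methoxy-N-methylacetamide
Product: 10 3-{3,4-bis[(tert-butyldimethylsilyl)oxy]phenyl}-N-methoxy-N-methyl-3-oxopropanamide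
Conditions: 6 (2.2 equiv), LiN(iPr)2 (2.2 equiv), THF, −78 °C; then 9, −78 → 0 °C; 1 M HCl
Reagents that add atoms: none
Why: Crossed Claisen condensation of the amide enolate with the aryl ester, driven by deprotonation of the β-keto amide product.

Step 7
Reactants: 10 3-{3,4-bis[(tert-butyldimethylsilyl)oxy]phenyl}-N-methoxy-N-methyl-3-oxopropanamide
Product: 11 (3S)-3-{3,4-bis[(tert-butyldimethylsilyl)oxy]phenyl}-3-hydroxy-N-methoxy-N-methylpropanamide
Conditions: RuCl[(S,S)-TsDPEN](p-cymene) (1 mol%), HCO2H/Et3N (5:2), EtOAc, 23 °C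
Reagents that add atoms: none
Why: Noyori–Ikariya asymmetric transfer hydrogenation; the (S,S)-catalyst reduces the aryl ketone with the same facial sense that gives (S)-1-phenylethanol from acetophenone, setting the (S)-benzylic carbinol that becomes C2.

Step 8
Reactants: 7 tert-butyl (4E,8R)-8-[(tert-butyldimethylsilyl)oxy]-5,9-dimethyl-2-(3-oxobutanoyl)deca-4,9-dienoate; 11 (3S)-3-{3,4-bis[(tert-butyldimethylsilyl)oxy]phenyl}-3-hydroxy-N-methoxy-N-methylpropanamide
Product: 12 tert-butyl (4E,8R)-2-[(7S)-7-{3,4-bis[(tert-butyldimethylsilyl)oxy]phenyl}-7-hydroxy-3,5-dioxoheptanoyl]-8-[(tert-butyldimethylsilyl)oxy]-5,9-dimethyldeca-4,9-dienoate (acyclic, enol tautomers)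
Conditions: 7, LiN(iPr)2 (3.3 equiv), THF, −78 → 0 °C; then lithium alkoxide of 11 (11 + LiN(iPr)2, 1.05 equiv, −78 °C), −78 → −20 °C; AcOH, −78 °C
Reagents that add atoms: none
Why: Harris-type polyanion acylation; the last-formed terminal carbanion of the diketo ester trianion is the most nucleophilic site and adds to the Weinreb amide, while the β-alkoxide cannot be eliminated, so the carbinol centre is preserved.

Step 9
Reactants: 12 tert-butyl (4E,8R)-2-[(7S)-7-{3,4-bis[(tert-butyldimethylsilyl)oxy]phenyl}-7-hydroxy-3,5-dioxoheptanoyl]-8-[(tert-butyldimethylsilyl)oxy]-5,9-dimethyldeca-4,9-dienoate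
Product: 15 (2S)-2-{3,4-bis[(tert-butyldimethylsilyl)oxy]phenyl}-6-[(2E,6R)-6-[(tert-butyldimethylsilyl)oxy]-3,7-dimethylocta-2,7-dien-1-yl]-5,7-dihydroxy-2,3-dihydro-4H-chromen-4-one, via dihydropyranone tert-butyl ester 13 (not isolated), via acylketene 14 (not isolated)
Conditions: CSA (5 mol%), 4 Å MS, xylenes, 23 °C; then 2,6-lutidine (0.1 equiv), dilution to 2 mM, 140 °C
Reagents that add atoms: none
Why: Proposed new method: under mild acid the benzylic hydroxyl adds to the C5 ketone and water is lost (the known cyclodehydration of δ-hydroxy-β-diketones to 2,3-dihydro-4-pyranones), closing ring C with the C2–O bond untouched (2S retained) and fixing the ring oxygen on the future C8a; at 140 °C the α-substituted tert-butyl β-keto ester of 13 expels tert-butanol (the known thermal route to acylketenes), and the enol of ketene 14 is a dienylketene that closes by 6π-electrocyclization onto the nucleophilic pyranone α-carbon and tautomerizes to phloroglucinol ring A, so the ketene carbon becomes C5–OH, its α-carbon carries the side chain at C6 and no 8-substituted isomer can form; the closest known reactions are ketene-based biomimetic aromatization of polyketo esters and dioxinones and the dienylketene electrocyclization that ends the Danheiser benzannulation.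

Step 10
Reactants: 15 (2S)-2-{3,4-bis[(tert-butyldimethylsilyl)oxy]phenyl}-6-[(2E,6R)-6-[(tert-butyldimethylsilyl)oxy]-3,7-dimethylocta-2,7-dien-1-yl]-5,7-dihydroxy-2,3-dihydro-4H-chromen-4-one
Product: 16 (2S)-2-(3,4-dihydroxyphenyl)-5,7-dihydroxy-6-[(2E,6R)-6-hydroxy-3,7-dimethylocta-2,7-dien-1-yl]-2,3-dihydro-4H-chromen-4-one
Conditions: HF·pyridine, pyridine, THF, 0 → 23 °C
Reagents that add atoms: none
Why: Buffered fluoride desilylation removes the two aryl and the allylic silyl ethers without base, so the flavanone does not open to its chalcone (C2 is not racemized) and the allylic alcohol is not ionized.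

**Compound list**

1 | geranyl acetate, (2E)-3,7-dimethylocta-2,6-dien-1-yl acetate | CC(C)=CCC/C(C)=C/COC(C)=O | starting material
2 | (2E)-5-[(2R)-3,3-dimethyloxiran-2-yl]-3-methylpent-2-en-1-yl acetate | CC1(C)O[C@@H]1CC/C(C)=C/COC(C)=O | intermediate
3 | (2E,6R)-6-[(tert-butyldimethylsilyl)oxy]-3,7-dimethylocta-2,7-dien-1-yl acetate | C=C(C)[C@H](O[Si](C)(C)C(C)(C)C)CC/C(C)=C/COC(C)=O | intermediate
4 | tert-butyl acetoacetate | CC(=O)CC(=O)OC(C)(C)C | starting material
5 | tert-butyl (4E,8R)-2-acetyl-8-[(tert-butyldimethylsilyl)oxy]-5,9-dimethyldeca-4,9-dienoate | CC(=O)C(C/C=C(\C)CC[C@@H](O[Si](C)(C)C(C)(C)C)C(C)=C)C(=O)OC(C)(C)C | intermediate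
6 | N-methoxy-N-methylacetamide | CC(=O)N(C)OC | starting material
7 | tert-butyl (4E,8R)-8-[(tert-butyldimethylsilyl)oxy]-5,9-dimethyl-2-(3-oxobutanoyl)deca-4,9-dienoate | CC(=O)CC(=O)C(C/C=C(\C)CC[C@@H](O[Si](C)(C)C(C)(C)C)C(C)=C)C(=O)OC(C)(C)C | intermediate
8 | ethyl 3,4-dihydroxybenzoate | CCOC(=O)c1ccc(O)c(O)c1 | starting material
9 | ethyl 3,4-bis[(tert-butyldimethylsilyl)oxy]benzoate | CCOC(=O)c1ccc(O[Si](C)(C)C(C)(C)C)c(O[Si](C)(C)C(C)(C)C)c1 | intermediate
10 | 3-{3,4-bis[(tert-butyldimethylsilyl)oxy]phenyl}-N-methoxy-N-methyl-3-oxopropanamide | CON(C)C(=O)CC(=O)c1ccc(O[Si](C)(C)C(C)(C)C)c(O[Si](C)(C)C(C)(C)C)c1 | intermediate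
11 | (3S)-3-{3,4-bis[(tert-butyldimethylsilyl)oxy]phenyl}-3-hydroxy-N-methoxy-N-methylpropanamide | CON(C)C(=O)C[C@H](O)c1ccc(O[Si](C)(C)C(C)(C)C)c(O[Si](C)(C)C(C)(C)C)c1 | intermediate
12 | tert-butyl (4E,8R)-2-[(7S)-7-{3,4-bis[(tert-butyldimethylsilyl)oxy]phenyl}-7-hydroxy-3,5-dioxoheptanoyl]-8-[(tert-butyldimethylsilyl)oxy]-5,9-dimethyldeca-4,9-dienoate | CC(C)(C)OC(=O)C(C/C=C(\C)CC[C@@H](O[Si](C)(C)C(C)(C)C)C(C)=C)C(=O)CC(=O)CC(=O)C[C@H](O)c1ccc(O[Si](C)(C)C(C)(C)C)c(O[Si](C)(C)C(C)(C)C)c1 | intermediate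
13 | tert-butyl (4E,8R)-2-{[(2S)-2-{3,4-bis[(tert-butyldimethylsilyl)oxy]phenyl}-4-oxo-3,4-dihydro-2H-pyran-6-yl]acetyl}-8-[(tert-butyldimethylsilyl)oxy]-5,9-dimethyldeca-4,9-dienoate | CC(C)(C)OC(=O)C(C/C=C(\C)CC[C@@H](O[Si](C)(C)C(C)(C)C)C(C)=C)C(=O)CC1=CC(=O)C[C@@H](c2ccc(O[Si](C)(C)C(C)(C)C)c(O[Si](C)(C)C(C)(C)C)c2)O1 | intermediate
14 | (2S)-2-{3,4-bis[(tert-butyldimethylsilyl)oxy]phenyl}-6-{(5E,9R)-9-[(tert-butyldimethylsilyl)oxy]-6,10-dimethyl-2-oxo-3-(oxomethylidene)undeca-5,10-dien-1-yl}-2,3-dihydro-4H-pyran-4-one (acylketene) | O=C=C(C/C=C(\C)CC[C@@H](O[Si](C)(C)C(C)(C)C)C(C)=C)C(=O)CC1=CC(=O)C[C@@H](c2ccc(O[Si](C)(C)C(C)(C)C)c(O[Si](C)(C)C(C)(C)C)c2)O1 | intermediate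
15 | (2S)-2-{3,4-bis[(tert-butyldimethylsilyl)oxy]phenyl}-6-[(2E,6R)-6-[(tert-butyldimethylsilyl)oxy]-3,7-dimethylocta-2,7-dien-1-yl]-5,7-dihydroxy-2,3-dihydro-4H-chromen-4-one | C=C(C)[C@H](O[Si](C)(C)C(C)(C)C)CC/C(C)=C/Cc1c(O)cc2c(c1O)C(=O)C[C@@H](c1ccc(O[Si](C)(C)C(C)(C)C)c(O[Si](C)(C)C(C)(C)C)c1)O2 | intermediate
16 | (2S)-2-(3,4-dihydroxyphenyl)-5,7-dihydroxy-6-[(2E,6R)-6-hydroxy-3,7-dimethylocta-2,7-dien-1-yl]-2,3-dihydro-4H-chromen-4-one | C=C(C)[C@H](O)CC/C(C)=C/Cc1c(O)cc2c(c1O)C(=O)C[C@@H](c1ccc(O)c(O)c1)O2 | target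

**Step count and risks**

Total steps: 10. Longest linear sequence: 7 (steps 1, 2, 3, 4, 8, 9, 10); steps 5–7 form the convergent aryl branch.

Most likely to fail:

1. Step 9 (double ring closure). The risks are:
   - acid turning the 1,3,5-triketone into a 4-pyranone before the hydroxyl closes ring C;
   - ketene forming before ring C exists and collapsing to a 4-hydroxy-2-pyranone;
   - acid ionizing the electron-rich benzylic carbinol, which would erode the 2S centre;
   - acidolysis of the tert-butyl ester followed by decarboxylation.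

   Fallback: replace the tert-butyl ester by a dioxinone, which masks C3 and releases the ketene at lower temperature. It sets out from 5. Heating 5 in acetone (sealed tube, 130 °C) traps the derived acylketene as 5-substituted 2,2,6-trimethyl-1,3-dioxin-4-one F1. γ-Lithiation with LiN(iPr)2 and acylation with 6 gives keto-dioxinone F2. The dianion of F2 is acylated with the lithium alkoxide of 11 to give hydroxy diketo-dioxinone F3. CSA at 23 °C closes ring C to pyranone-dioxinone F4. At 110 °C in toluene F4 loses acetone and gives the same ketene, so the fallback comes back to the route at 14 and then 15.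

2. Step 8 (trianion acylation). The risks are incomplete or mis-placed polyanion formation (acylation at C4 instead of the terminal methyl) and proton transfer from the amide instead of addition.

   Fallback: join the fragments by aldol addition and oxidize afterwards. It sets out from 11. TESCl/imidazole gives triethylsilyl ether F5. iBu2AlH at −78 °C reduces the Weinreb amide to aldehyde F6. The trianion of 7 adds to F6 to give aldol adduct F7 (mixture at the new carbinol). Dess–Martin periodinane oxidizes that carbinol to triketone silyl ether F8. AcOH/THF/H2O removes the triethylsilyl group, and the fallback comes back to the route at 12.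

3. Step 2 (epoxide to allylic silyl ether). The risks are cation–alkene cyclization of the activated epoxide onto the 2,3-alkene and a semipinacol shift to a ketone.

   Fallback: build the carbinol by asymmetric alkenylation of an aldehyde. It sets out from 2, whose stereocentre is then no longer needed. H5IO6 in THF/H2O cleaves the epoxide to aldehyde F9. Catalytic asymmetric Nozaki–Hiyama–Kishi addition of 2-bromopropene (CrCl2 cat., NiCl2 cat., Mn, TMSCl, chiral oxazoline–sulfonamide ligand) gives 6R allylic alcohol F10. TBSCl/imidazole silylates it, and the fallback comes back to the route at 3.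

**Further compounds**

F1 | step 9 | 5-[(2E,6R)-6-[(tert-butyldimethylsilyl)oxy]-3,7-dimethylocta-2,7-dien-1-yl]-2,2,6-trimethyl-4H-1,3-dioxin-4-one | CC1=C(C/C=C(\C)CC[C@@H](O[Si](C)(C)C(C)(C)C)C(C)=C)C(=O)OC(C)(C)O1
F2 | step 9 | 5-[(2E,6R)-6-[(tert-butyldimethylsilyl)oxy]-3,7-dimethylocta-2,7-dien-1-yl]-2,2-dimethyl-6-(2-oxopropyl)-4H-1,3-dioxin-4-one | CC(=O)CC1=C(C/C=C(\C)CC[C@@H](O[Si](C)(C)C(C)(C)C)C(C)=C)C(=O)OC(C)(C)O1
F3 | step 9 | 6-[(6S)-6-{3,4-bis[(tert-butyldimethylsilyl)oxy]phenyl}-6-hydroxy-2,4-dioxohexyl]-5-[(2E,6R)-6-[(tert-butyldimethylsilyl)oxy]-3,7-dimethylocta-2,7-dien-1-yl]-2,2-dimethyl-4H-1,3-dioxin-4-one | O=C(C[C@H](O)c1ccc(O[Si](C)(C)C(C)(C)C)c(O[Si](C)(C)C(C)(C)C)c1)CC(=O)CC1=C(C/C=C(\C)CC[C@@H](O[Si](C)(C)C(C)(C)C)C(C)=C)C(=O)OC(C)(C)O1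
F4 | step 9 | 6-{[(2S)-2-{3,4-bis[(tert-butyldimethylsilyl)oxy]phenyl}-4-oxo-3,4-dihydro-2H-pyran-6-yl]methyl}-5-[(2E,6R)-6-[(tert-butyldimethylsilyl)oxy]-3,7-dimethylocta-2,7-dien-1-yl]-2,2-dimethyl-4H-1,3-dioxin-4-one | CC1(C)OC(=O)C(C/C=C(\C)CC[C@@H](O[Si](C)(C)C(C)(C)C)C(C)=C)=C(CC2=CC(=O)C[C@@H](c3ccc(O[Si](C)(C)C(C)(C)C)c(O[Si](C)(C)C(C)(C)C)c3)O2)O1
F5 | step 8 | (3S)-3-{3,4-bis[(tert-butyldimethylsilyl)oxy]phenyl}-N-methoxy-N-methyl-3-[(triethylsilyl)oxy]propanamide | CON(C)C(=O)C[C@H](O[Si](CC)(CC)CC)c1ccc(O[Si](C)(C)C(C)(C)C)c(O[Si](C)(C)C(C)(C)C)c1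
F6 | step 8 | (3S)-3-{3,4-bis[(tert-butyldimethylsilyl)oxy]phenyl}-3-[(triethylsilyl)oxy]propanal | O=CC[C@H](O[Si](CC)(CC)CC)c1ccc(O[Si](C)(C)C(C)(C)C)c(O[Si](C)(C)C(C)(C)C)c1
F7 | step 8 | tert-butyl (4E,8R)-2-[(7S)-7-{3,4-bis[(tert-butyldimethylsilyl)oxy]phenyl}-5-hydroxy-3-oxo-7-[(triethylsilyl)oxy]heptanoyl]-8-[(tert-butyldimethylsilyl)oxy]-5,9-dimethyldeca-4,9-dienoate | CC(C)(C)OC(=O)C(C/C=C(\C)CC[C@@H](O[Si](C)(C)C(C)(C)C)C(C)=C)C(=O)CC(=O)CC(O)C[C@H](O[Si](CC)(CC)CC)c1ccc(O[Si](C)(C)C(C)(C)C)c(O[Si](C)(C)C(C)(C)C)c1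
F8 | step 8 | tert-butyl (4E,8R)-2-[(7S)-7-{3,4-bis[(tert-butyldimethylsilyl)oxy]phenyl}-3,5-dioxo-7-[(triethylsilyl)oxy]heptanoyl]-8-[(tert-butyldimethylsilyl)oxy]-5,9-dimethyldeca-4,9-dienoate | CC(C)(C)OC(=O)C(C/C=C(\C)CC[C@@H](O[Si](C)(C)C(C)(C)C)C(C)=C)C(=O)CC(=O)CC(=O)C[C@H](O[Si](CC)(CC)CC)c1ccc(O[Si](C)(C)C(C)(C)C)c(O[Si](C)(C)C(C)(C)C)c1
F9 | step 2 | (2E)-3-methyl-6-oxohex-2-en-1-yl acetate | O=CCC/C(C)=C/COC(C)=O
F10 | step 2 | (2E,6R)-6-hydroxy-3,7-dimethylocta-2,7-dien-1-yl acetate | C=C(C)[C@H](O)CC/C(C)=C/COC(C)=O
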